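**Retrosynthetic overview**
1. The target is a 2,3-trans-3,4-trans 4-arylflavan-3-ol; the last disconnection removes only two MOM ethers (O7 and O4').
2. Key disconnection: C4 of the flavan to C2 of the 3,5-dihydroxyphenyl ring of piceatannol, cut together with O1–C2 of the pyran ring. This leads back to the acyclic phenolic epoxy carbinol 9 and piceatannol 10, joined in a one-pot acid cascade (6-endo epoxide opening, then C4 ionisation and Friedel–Crafts arylation).
3. Enabling feature: C4 is benzylic to the A ring, para to O7 (through C4a) and ortho to O1 (through C8a), so its carbinol ionises easily. C2 is benzylic to the B ring and para to O4', so the epoxide opens there. C2 of the stilbene's resorcinol ring is para to one hydroxyl and ortho to the other.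
4. Compound 9 comes from chalcone 6 (Claisen–Schmidt) by Juliá–Colonna epoxidation, NaBH4 reduction and Pd(0) deallylation. The epoxidation is the only external source of chirality: its two carbons become C3 (retention) and C2 (inversion).
5. Ring order: transient oxirane (step 5), then the pyran ring (step 8), the only ring of the target that is built; all arenes are bought.

Key step: step 8

Remark: piceatannol (10) is taken as a commercial starting material. The carbinol centre of 8 and 9 and C4 of 11 are carried as mixtures because this carbon becomes planar in step 8.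

**Step 1**
Reactants: 1 2,4-dihydroxyacetophenone
Product: 2 1-[2-hydroxy-4-(methoxymethoxy)phenyl]ethanone
Conditions: MOMCl (1.1 equiv), K2CO3, acetone, 0 °C → rt
Reagents that add atoms: chloromethyl methyl ether, COCCl
Why: Williamson-type MOM protection, selective for the 4-OH because the 2-OH is held in a hydrogen bond to the ketone.

**Step 2**
Reactants: 2 1-[2-hydroxy-4-(methoxymethoxy)phenyl]ethanone
Product: 3 1-[4-(methoxymethoxy)-2-(prop-2-en-1-yloxy)phenyl]ethanone
Conditions: allyl bromide, K2CO3, KI (cat.), DMF, 60 °C
Reagents that add atoms: allyl bromide, C=CCBr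
Why: Williamson etherification of the chelated phenol under more forcing conditions; allyl is chosen because Pd(0) can later remove it without acid.

**Step 3**
Reactants: 4 4-hydroxybenzaldehyde
Product: 5 4-(methoxymethoxy)benzaldehyde
Conditions: MOMCl, K2CO3, acetone, 0 °C → rt
Reagents that add atoms: chloromethyl methyl ether, COCCl
Why: Williamson-type MOM protection of a phenol; the aldehyde is inert to these conditions.

**Step 4**
Reactants: 3 1-[4-(methoxymethoxy)-2-(prop-2-en-1-yloxy)phenyl]ethanone; 5 4-(methoxymethoxy)benzaldehyde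
Product: 6 (E)-1-[4-(methoxymethoxy)-2-(prop-2-en-1-yloxy)phenyl]-3-[4-(methoxymethoxy)phenyl]prop-2-en-1-one
Conditions: KOH (aq. 50%), EtOH, rt
Reagents that add atoms: none
Why: Claisen–Schmidt condensation should give the thermodynamic (E)-chalcone, and MOM and allyl ethers are stable to base.

**Step 5**
Reactants: 6 (E)-chalcone
Product: 7 [(2R,3S)-3-[4-(methoxymethoxy)phenyl]oxiran-2-yl][4-(methoxymethoxy)-2-(prop-2-en-1-yloxy)phenyl]methanone (trans-epoxy ketone)
Conditions: poly-L-leucine, urea–H2O2, DBU, THF, rt
Reagents that add atoms: urea–hydrogen peroxide, NC(N)=O.OO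
Why: Juliá–Colonna asymmetric nucleophilic epoxidation of a chalcone, in which the L-polyleucine helix should direct hydroperoxide to one enone face to give the trans-(2R,3S)-epoxide (the source of C3 and C2), while the allyl ether alkene is inert to hydroperoxide anion.

**Step 6**
Reactants: 7 trans-(2R,3S)-epoxy ketone
Product: 8 [(2S,3S)-3-[4-(methoxymethoxy)phenyl]oxiran-2-yl][4-(methoxymethoxy)-2-(prop-2-en-1-yloxy)phenyl]methanol (both carbinol epimers)
Conditions: NaBH4, MeOH/THF, 0 °C
Reagents that add atoms: none
Why: borohydride 1,2-reduction of an α,β-epoxy ketone leaves the epoxide intact, and the new carbinol centre need not be controlled because it is ionised in step 8.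

**Step 7**
Reactants: 8 allyl-protected epoxy carbinol
Product: 9 [2-hydroxy-4-(methoxymethoxy)phenyl][(2S,3S)-3-[4-(methoxymethoxy)phenyl]oxiran-2-yl]methanol (both carbinol epimers; used at once without chromatography)
Conditions: Pd(PPh3)4 (5 mol%), morpholine, THF, 0 °C → rt, short reaction time; pH 7 buffer wash
Reagents that add atoms: none
Why: Tsuji–Trost-type Pd(0) deallylation of an aryl allyl ether with an amine as allyl acceptor is close to neutral, so the acid-labile epoxide and the MOM ethers should survive.

**Step 8**
Reactants: 9 phenolic epoxy carbinol; 10 piceatannol, (E)-3,3',4',5-tetrahydroxystilbene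
Product: 12 (2R,3S,4S)-4-[2-[(E)-2-(3,4-dihydroxyphenyl)ethenyl]-4,6-dihydroxyphenyl]-7-(methoxymethoxy)-2-[4-(methoxymethoxy)phenyl]-3,4-dihydro-2H-chromen-3-ol, via flavan-3,4-diol 11 (not isolated)
Conditions: 10 (3 equiv), (PhO)2P(O)OH (10 mol%), HFIP/MeCN (1:1), −20 °C → rt, Ar
Reagents that add atoms: none
Why: Proposed new method: the acid first activates the aryl epoxide, whose benzylic C–O bond (para to the 4-MOMO group) is opened by the ortho phenol in a 6-endo-tet closure of the pyran ring to give flavan-3,4-diol 11, and the same acid then ionises the C4 carbinol of 11 to a flavan-4-yl cation stabilised by O1 (ortho) and O7 (para), which C2 of the resorcinol ring of 10 captures in a Friedel–Crafts alkylation with loss of water. The closest known reaction types are the acid-catalysed 6-endo phenol–epoxide cyclisation of 1,3-diarylpropene oxides to 2,3-trans-flavan-3-ols and the biomimetic acid-catalysed coupling of flavan-3,4-diols with phenolic nucleophiles; what is new is running both from an acyclic epoxy carbinol in one operation. C2 is set by inversion at the epoxide carbon (the S centre becomes 2R, and any SN1 leakage also favours 2,3-trans), C3 is carried over from the epoxide with retention, and C4 is set by attack of the arene on the half-chair cation anti to the C3 hydroxyl, giving the all-equatorial 2,3-trans-3,4-trans (4S) product, which is also the thermodynamic one. The step needs 6-endo over 5-exo opening (secured by the p-alkoxybenzylic epoxide carbon and the inductively deactivated carbinol-bearing carbon), intramolecular before intermolecular capture of the epoxide (secured by the ortho phenol and the low starting temperature), attack at C2 of the stilbene (the position para to one hydroxyl and ortho to the other, where 3,5-dihydroxystilbenes are alkylated by flavan-4-yl cations) and monoalkylation (secured by excess 10).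

**Step 9**
Reactants: 12 bis-MOM ether of the target
Product: 13 (2R,3S,4S)-4-[2-[(E)-2-(3,4-dihydroxyphenyl)ethenyl]-4,6-dihydroxyphenyl]-2-(4-hydroxyphenyl)-3,4-dihydro-2H-chromene-3,7-diol (target)
Conditions: HCl (2 M in MeOH), MeOH/THF, rt → 35 °C, Ar
Reagents that add atoms: none
Why: acid-catalysed acetal exchange (MOM cleavage) in methanol touches no stereocentre, and the 5-deoxy A ring should make the C4–aryl bond resistant to dilute acid.

**Compound list**
1 | 2,4-dihydroxyacetophenone | CC(=O)c1ccc(O)cc1O | starting material
2 | 1-[2-hydroxy-4-(methoxymethoxy)phenyl]ethanone | CC(=O)c1ccc(OCOC)cc1O | intermediate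
3 | 1-[4-(methoxymethoxy)-2-(prop-2-en-1-yloxy)phenyl]ethanone | CC(=O)c1ccc(OCOC)cc1OCC=C | intermediate
4 | 4-hydroxybenzaldehyde | O=Cc1ccc(O)cc1 | starting material
5 | 4-(methoxymethoxy)benzaldehyde | COCOc1ccc(C=O)cc1 | intermediate
6 | (E)-1-[4-(methoxymethoxy)-2-(prop-2-en-1-yloxy)phenyl]-3-[4-(methoxymethoxy)phenyl]prop-2-en-1-one | O=C(/C=C/c1ccc(OCOC)cc1)c1ccc(OCOC)cc1OCC=C | intermediate
7 | [(2R,3S)-3-[4-(methoxymethoxy)phenyl]oxiran-2-yl][4-(methoxymethoxy)-2-(prop-2-en-1-yloxy)phenyl]methanone | O=C(c1ccc(OCOC)cc1OCC=C)[C@@H]1O[C@H]1c1ccc(OCOC)cc1 | intermediate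
8 | [(2S,3S)-3-[4-(methoxymethoxy)phenyl]oxiran-2-yl][4-(methoxymethoxy)-2-(prop-2-en-1-yloxy)phenyl]methanol, carbinol epimers | OC(c1ccc(OCOC)cc1OCC=C)[C@@H]1O[C@H]1c1ccc(OCOC)cc1 | intermediate
9 | [2-hydroxy-4-(methoxymethoxy)phenyl][(2S,3S)-3-[4-(methoxymethoxy)phenyl]oxiran-2-yl]methanol, carbinol epimers | OC(c1ccc(OCOC)cc1O)[C@@H]1O[C@H]1c1ccc(OCOC)cc1 | intermediate
10 | piceatannol, 4-[(E)-2-(3,5-dihydroxyphenyl)ethenyl]benzene-1,2-diol | Oc1cc(O)cc(/C=C/c2ccc(O)c(O)c2)c1 | starting material
11 | (2R,3S)-7-(methoxymethoxy)-2-[4-(methoxymethoxy)phenyl]-3,4-dihydro-2H-chromene-3,4-diol, C4 epimers | COCOc1ccc([C@H]2Oc3cc(OCOC)ccc3C(O)[C@@H]2O)cc1 | intermediate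
12 | (2R,3S,4S)-4-[2-[(E)-2-(3,4-dihydroxyphenyl)ethenyl]-4,6-dihydroxyphenyl]-7-(methoxymethoxy)-2-[4-(methoxymethoxy)phenyl]-3,4-dihydro-2H-chromen-3-ol | COCOc1ccc([C@H]2Oc3cc(OCOC)ccc3[C@@H](c3c(O)cc(O)cc3/C=C/c3ccc(O)c(O)c3)[C@@H]2O)cc1 | intermediate
13 | (2R,3S,4S)-4-[2-[(E)-2-(3,4-dihydroxyphenyl)ethenyl]-4,6-dihydroxyphenyl]-2-(4-hydroxyphenyl)-3,4-dihydro-2H-chromene-3,7-diol | Oc1ccc([C@H]2Oc3cc(O)ccc3[C@@H](c3c(O)cc(O)cc3/C=C/c3ccc(O)c(O)c3)[C@@H]2O)cc1 | target

**Step count**
Total steps: 9. Longest linear sequence: 8 steps (1 → 2 → 3 → 6 → 7 → 8 → 9 → 12 → 13; steps 1, 2, 4, 5, 6, 7, 8, 9).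

**Steps most likely to fail**

Step 8 (proposed new method). The opened epoxide may be captured by the stilbene or the solvent before the phenol closes the ring, the arene may enter C4 with poor facial or positional selectivity, or the MOM ethers may be lost under the acid. The fallback uses known chemistry, sets out from 9 and returns at 12; it separates ring closure from coupling and controls C4 by anchimeric assistance. Compound 9 is cyclised alone with PPTS in CH2Cl2 and diol 11 is isolated. Acetylation (Ac2O, pyridine, DMAP) gives 3,4-di-O-acetyl flavan-3,4-diol F1. F1 is coupled with 10 under BF3·OEt2 in THF/CH2Cl2 at −40 °C: the 4-acetate leaves, the 3-acetate bridges the cation as a cis-fused dioxolanylium ion, and the arene must enter trans to O3. This gives 3-O-acetyl coupling product F2, whose ester is removed with K2CO3 in degassed MeOH to give 12.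

Step 7. When the phenol is unmasked next to the labile epoxide at the alcohol oxidation level, the epoxide may be opened early by phenoxide in the 5-exo mode or by the amine. The fallback sets out from 7 and returns at 11; it closes the pyran ring at the ketone level. Ketone 7 is deallylated under the same Pd(0)/morpholine conditions to 2'-hydroxy epoxy ketone F4, in which the phenol is tied up by the carbonyl. PPTS in CH2Cl2 then effects 6-endo cyclisation with inversion to trans-dihydroflavonol F5. NaBH4 in MeOH reduces F5 to 11, expected mainly as its (4R), 3,4-trans epimer. Compound 11 is isolated and coupled with 10 under the step 8 conditions.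

Step 5. Nucleophilic epoxidation of an electron-rich chalcone with an ortho alkoxy group may give low conversion or low enantioselectivity, and the labile epoxy ketone may degrade on purification. The fallback sets out from 6 and returns at 8; it uses electrophilic, catalyst-controlled epoxidation at the alcohol level. Luche reduction (NaBH4, CeCl3·7H2O, MeOH, −20 °C) gives racemic allylic alcohol F3. Shi epoxidation with the enantiomer of the fructose-derived ketone (Oxone, K2CO3, Bu4NHSO4, MeCN/dimethoxymethane/buffer, 0 °C) should epoxidise the electron-rich trans-styrenyl alkene, in preference to the allyl ether alkene, to the (2S,3S)-epoxide in both carbinol epimers, which is 8.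

**Further compounds**
F1 | step 8 | 3,4-di-O-acetyl derivative of 11 (C4 epimers) | COCOc1ccc([C@H]2Oc3cc(OCOC)ccc3C(OC(C)=O)[C@@H]2OC(C)=O)cc1
F2 | step 8 | 3-O-acetyl derivative of 12 | COCOc1ccc([C@H]2Oc3cc(OCOC)ccc3[C@@H](c3c(O)cc(O)cc3/C=C/c3ccc(O)c(O)c3)[C@@H]2OC(C)=O)cc1
F3 | step 5 | (E)-1-[4-(methoxymethoxy)-2-(prop-2-en-1-yloxy)phenyl]-3-[4-(methoxymethoxy)phenyl]prop-2-en-1-ol (racemic) | OC(/C=C/c1ccc(OCOC)cc1)c1ccc(OCOC)cc1OCC=C
F4 | step 7 | [2-hydroxy-4-(methoxymethoxy)phenyl][(2R,3S)-3-[4-(methoxymethoxy)phenyl]oxiran-2-yl]methanone | O=C(c1ccc(OCOC)cc1O)[C@@H]1O[C@H]1c1ccc(OCOC)cc1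
F5 | step 7 | (2R,3R)-3-hydroxy-7-(methoxymethoxy)-2-[4-(methoxymethoxy)phenyl]-2,3-dihydro-4H-chromen-4-one | COCOc1ccc([C@H]2Oc3cc(OCOC)ccc3C(=O)[C@@H]2O)cc1
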